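**Plan**

- Enabling feature: in the resorcinol ring the C17 chain sits on C5 and the hydroxyls on C1 and C3, both meta to it. This is the folding pattern of a tetraketide in which ring C5 is the former acyl carbon of a 12-hydroxyoctadec-9-enoyl starter.
- Retrosynthetic cuts, in order: (i) a CO2Me is put back on ring C6 (forward: decarboxylation); (ii) ring bond C5–C6 (forward: intramolecular aldol, then aromatisation); (iii) bond C4–C5 (forward: Claisen acylation of a 3,5-dioxohexanoate trianion by the C18 ester).
- Forward order: the chain is joined first (acyl carbon of the silylated hydroxy-oleate to C6 of methyl 3,5-dioxohexanoate), the single ring closes next, and removal of the silyl group and the ester carbon comes last.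
- Stereochemistry: the 11S carbinol is C12 of natural (R)-methyl ricinoleate after one Mitsunobu inversion; the 8Z alkene is the native 9Z alkene and is never touched.

Key step: step 5

Assumption: methyl ricinoleate (natural, 9Z,12R) and methyl 3,5-dioxohexanoate are taken as catalogue compounds, and LDA is used as a commercial solution.

**Route**

Step 1
Reactants: 1 methyl (9Z,12R)-12-hydroxyoctadec-9-enoate (methyl ricinoleate)
Product: 2 methyl (9Z,12S)-12-(4-nitrobenzoyloxy)octadec-9-enoate
Conditions: 4-O2NC6H4CO2H (1.5 equiv), PPh3 (1.5 equiv), DIAD (1.5 equiv), THF, 0 °C → rt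
Reagents that add atoms: 4-nitrobenzoic acid, O=C(O)c1ccc(cc1)[N+](=O)[O-]
Why: Mitsunobu reaction, in which the alcohol is activated as an alkoxyphosphonium ion and displaced by 4-nitrobenzoate in an SN2 step, so C12 should invert from R to S; the acidic pronucleophile keeps elimination low, and the methyl ester and Z alkene are inert.

Step 2
Reactants: 2 methyl (9Z,12S)-12-(4-nitrobenzoyloxy)octadec-9-enoate
Product: 3 methyl (9Z,12S)-12-hydroxyoctadec-9-enoate
Conditions: K2CO3 (0.3 equiv), MeOH, rt
Reagents that add atoms: none
Why: Base-catalysed transesterification (methanolysis) removes the activated aryl ester by acyl–oxygen cleavage, so the S centre is untouched, while exchange at the fatty methyl ester is degenerate in methanol.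

Step 3
Reactants: 3 methyl (9Z,12S)-12-hydroxyoctadec-9-enoate
Product: 4 methyl (9Z,12S)-12-(tert-butyldimethylsilyloxy)octadec-9-enoate
Conditions: TBSCl (1.3 equiv), imidazole (2.5 equiv), DMF, rt
Reagents that add atoms: tert-butyldimethylsilyl chloride (TBSCl), CC(C)(C)[Si](C)(C)Cl
Why: Imidazole-promoted silylation of a secondary alcohol should give an ether that withstands lithium polyanions and carbonate in methanol; it removes the acidic OH before the Claisen step and leaves the stereocentre alone.

Step 4
Reactants: 4 methyl (9Z,12S)-12-(tert-butyldimethylsilyloxy)octadec-9-enoate; 5 methyl 3,5-dioxohexanoate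
Product: 7 methyl (15Z,18S)-18-(tert-butyldimethylsilyloxy)-3,5,7-trioxotetracos-15-enoate, via trilithium trianion of methyl 3,5-dioxohexanoate 6 (not isolated)
Conditions: 5 (3.0 equiv), LDA (9.0 equiv), THF, −78 → 0 °C; then 4 (1.0 equiv), 0 °C → rt; AcOH, −78 °C; crude 7 used at once
Reagents that add atoms: none
Why: Claisen acylation of a tricarbonyl polyanion, a known reaction of this trianion with esters: LDA removes the protons at C2, C4 and C6 of 5, and the last-formed, most basic C6 carbanion of 6 should attack the ester carbonyl of 4 and expel methoxide, the excess trianion taking up the acidic proton of the product; no free LDA remains to enolise 4, and the silyl ether, alkene and stereocentre are spectators.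

Step 5
Reactants: 7 methyl (15Z,18S)-18-(tert-butyldimethylsilyloxy)-3,5,7-trioxotetracos-15-enoate
Product: 9 methyl 2,4-dihydroxy-6-[(8Z,11S)-11-(tert-butyldimethylsilyloxy)heptadec-8-enyl]benzoate, via cyclic aldol adduct 8 (not isolated)
Conditions: Cs2CO3 (2.0 equiv), MeOH, 0 °C → rt; then AcOH to pH 5
Reagents that add atoms: none
Why: Carbonate in methanol converts 7 into its enolates, and C2 of the C1–C3 keto-ester enolate should add to the C7 ketone to give aldol 8, which loses water by E1cB elimination and tautomerises at its two ring ketones to the phenol, an irreversible aromatic sink that the acetic acid stage completes. The closest known reaction type is the biogenetic-type aldol cyclisation of 3,5,7-trioxoalkanoate esters to 6-substituted 2,4-dihydroxybenzoates under mild base. The one ring (C2 to C7 of the chain, the future benzene) closes in the 6-(enolendo)-exo-trig mode, which is favoured for enolates. No lasting stereocentre is formed, since the two sp3 centres of 8 vanish on aromatisation and the C18 carbinol and the Z alkene lie eleven and eight carbons from C7. The step needs C2→C7 aldol closure to win over C6→C1 Claisen closure (acylphloroglucinol), O-cyclisation to pyranones and a C8→C3 aldol. The methyl ester is the poorest electrophile of the array and is conjugated with the enolate, no chelating Mg2+ is present, the medium is never acidic enough for pyranone formation, and the unactivated C8 methylene is not enolised by carbonate.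

Step 6
Reactants: 9 methyl 2,4-dihydroxy-6-[(8Z,11S)-11-(tert-butyldimethylsilyloxy)heptadec-8-enyl]benzoate
Product: 10 methyl 2,4-dihydroxy-6-[(8Z,11S)-11-hydroxyheptadec-8-enyl]benzoate
Conditions: HF·pyridine, THF/pyridine, 0 °C → rt
Reagents that add atoms: none
Why: Fluoride-mediated desilylation, driven by the strong Si–F bond, should free the secondary alcohol with retention, since only the Si–O bond breaks; the buffered reagent leaves the phenols, the methyl ester and the alkene unchanged.

Step 7
Reactants: 10 methyl 2,4-dihydroxy-6-[(8Z,11S)-11-hydroxyheptadec-8-enyl]benzoate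
Product: 12 target resorcinol 5-[(8Z,11S)-11-hydroxyheptadec-8-enyl]benzene-1,3-diol, via resorcylic acid 11 (not isolated)
Conditions: NaOH (2.5 M aq)/MeOH, reflux, Ar (degassed); then 2 M HCl to pH 2, 50 °C
Reagents that add atoms: none
Why: Saponification of the hindered salicylate-type ester followed by decarboxylation of the β-resorcylic acid 11, which loses CO2 through ipso protonation of the ring carbon ortho and para to the hydroxyls (the usual way such esters are taken to 5-alkylresorcinols); the carbinol and the isolated Z alkene should tolerate hot alkali and brief dilute acid, and exclusion of air protects the resorcinol dianion.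

**Compound list**

1 | methyl (9Z,12R)-12-hydroxyoctadec-9-enoate (methyl ricinoleate) | CCCCCC[C@@H](O)C/C=C\CCCCCCCC(=O)OC | starting material
2 | methyl (9Z,12S)-12-(4-nitrobenzoyloxy)octadec-9-enoate | CCCCCC[C@H](OC(=O)c1ccc(cc1)[N+](=O)[O-])C/C=C\CCCCCCCC(=O)OC | intermediate
3 | methyl (9Z,12S)-12-hydroxyoctadec-9-enoate | CCCCCC[C@H](O)C/C=C\CCCCCCCC(=O)OC | intermediate
4 | methyl (9Z,12S)-12-(tert-butyldimethylsilyloxy)octadec-9-enoate | CCCCCC[C@H](O[Si](C)(C)C(C)(C)C)C/C=C\CCCCCCCC(=O)OC | intermediate
5 | methyl 3,5-dioxohexanoate | CC(=O)CC(=O)CC(=O)OC | starting material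
6 | trilithium 2,4,6-trianion of methyl 3,5-dioxohexanoate (not isolated) | [Li+].[Li+].[Li+].C=C([O-])C=C([O-])C=C([O-])OC | intermediate
7 | methyl (15Z,18S)-18-(tert-butyldimethylsilyloxy)-3,5,7-trioxotetracos-15-enoate (enol tautomers) | CCCCCC[C@H](O[Si](C)(C)C(C)(C)C)C/C=C\CCCCCCCC(=O)CC(=O)CC(=O)CC(=O)OC | intermediate
8 | methyl 2-hydroxy-2-[(8Z,11S)-11-(tert-butyldimethylsilyloxy)heptadec-8-enyl]-4,6-dioxocyclohexane-1-carboxylate (cyclic aldol adduct, ring centres undefined, not isolated) | CCCCCC[C@H](O[Si](C)(C)C(C)(C)C)C/C=C\CCCCCCCC1(O)CC(=O)CC(=O)C1C(=O)OC | intermediate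
9 | methyl 2,4-dihydroxy-6-[(8Z,11S)-11-(tert-butyldimethylsilyloxy)heptadec-8-enyl]benzoate | CCCCCC[C@H](O[Si](C)(C)C(C)(C)C)C/C=C\CCCCCCCc1cc(O)cc(O)c1C(=O)OC | intermediate
10 | methyl 2,4-dihydroxy-6-[(8Z,11S)-11-hydroxyheptadec-8-enyl]benzoate | CCCCCC[C@H](O)C/C=C\CCCCCCCc1cc(O)cc(O)c1C(=O)OC | intermediate
11 | 2,4-dihydroxy-6-[(8Z,11S)-11-hydroxyheptadec-8-enyl]benzoic acid (sodium salt in the flask, not isolated) | CCCCCC[C@H](O)C/C=C\CCCCCCCc1cc(O)cc(O)c1C(=O)O | intermediate
12 | 5-[(8Z,11S)-11-hydroxyheptadec-8-enyl]benzene-1,3-diol | CCCCCC[C@H](O)C/C=C\CCCCCCCc1cc(O)cc(O)c1 | target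

**Count and risks**

Total step count: 7. Longest linear sequence: 7 steps (1 → 12); 5 enters at step 4 as bought.

Steps most likely to fail:

1. Step 4. The trianion may act as a base towards the enolisable ester 4 (proton transfer in place of C-acylation), or the tetracarbonyl product may cyclise at oxygen during the quench, so conversion to 7 could be poor. Fallback, setting out from 4 and returning at 7: 4 is converted with MeNH(OMe)·HCl and i-PrMgCl into the Weinreb amide (9Z,12S)-12-(tert-butyldimethylsilyloxy)-N-methoxy-N-methyloctadec-9-enamide F1. The keto-dioxinone 2,2-dimethyl-6-(2-oxopropyl)-4H-1,3-dioxin-4-one F2 is made by C-acetylation of the lithium dienolate of commercial 2,2,6-trimethyl-4H-1,3-dioxin-4-one. The dianion of F2 (LDA, 2 equiv, THF, −78 °C) is acylated at its terminal methyl by F1 to give the diketo-dioxinone 6-[(12Z,15S)-15-(tert-butyldimethylsilyloxy)-2,4-dioxohenicos-12-enyl]-2,2-dimethyl-4H-1,3-dioxin-4-one F3. Heating F3 in toluene with methanol at 110 °C releases an acylketene by retro-[4+2] loss of acetone, and methanol traps it as the trioxo ester 7.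

2. Step 5. Ring closure may go the wrong way (Claisen attack of C6 on the ester carbon, or O-cyclisation to pyranones), or the sequence may stall at the undehydrated aldol 8. Fallback, setting out from 4 and returning at 9: 4 is taken through the Weinreb amide F1 to the diketo-dioxinone F3 as described under step 4. F3 is then treated with triethylamine in dichloromethane, so that the same ring bond forms by aldol attack of the dioxinone α-carbon (the masked C2) on the chain-bearing ketone while the ester carbon is locked in the dioxinone and is a poor Claisen acceptor. Dehydration gives the benzodioxinone 7-hydroxy-5-[(8Z,11S)-11-(tert-butyldimethylsilyloxy)heptadec-8-enyl]-2,2-dimethyl-4H-benzo[d][1,3]dioxin-4-one F4. Methanolysis of F4 (K2CO3, MeOH, rt) opens the acetonide lactone to the methyl resorcylate 9.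

3. Step 1. The activated homoallylic alcohol may eliminate to a conjugated diene, or inversion may be incomplete, which would erode the enantiomeric purity carried to the target. Fallback, setting out from 1 and returning at 3: 1 is mesylated (MsCl, Et3N, CH2Cl2, 0 °C) to methyl (9Z,12R)-12-(methylsulfonyloxy)octadec-9-enoate F5. SN2 displacement with caesium acetate and 18-crown-6 in toluene at 80 °C gives the inverted acetate methyl (9Z,12S)-12-acetoxyoctadec-9-enoate F6. Methanolysis of F6 (K2CO3, MeOH) gives 3.

Further compounds
F1 | step 4 | (9Z,12S)-12-(tert-butyldimethylsilyloxy)-N-methoxy-N-methyloctadec-9-enamide | CCCCCC[C@H](O[Si](C)(C)C(C)(C)C)C/C=C\CCCCCCCC(=O)N(C)OC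
F2 | step 4 | 2,2-dimethyl-6-(2-oxopropyl)-4H-1,3-dioxin-4-one | CC(=O)CC1=CC(=O)OC(C)(C)O1
F3 | step 4 | 6-[(12Z,15S)-15-(tert-butyldimethylsilyloxy)-2,4-dioxohenicos-12-enyl]-2,2-dimethyl-4H-1,3-dioxin-4-one | CCCCCC[C@H](O[Si](C)(C)C(C)(C)C)C/C=C\CCCCCCCC(=O)CC(=O)CC1=CC(=O)OC(C)(C)O1
F4 | step 5 | 7-hydroxy-5-[(8Z,11S)-11-(tert-butyldimethylsilyloxy)heptadec-8-enyl]-2,2-dimethyl-4H-benzo[d][1,3]dioxin-4-one | CCCCCC[C@H](O[Si](C)(C)C(C)(C)C)C/C=C\CCCCCCCc1cc(O)cc2OC(C)(C)OC(=O)c12
F5 | step 1 | methyl (9Z,12R)-12-(methylsulfonyloxy)octadec-9-enoate | CCCCCC[C@@H](OS(C)(=O)=O)C/C=C\CCCCCCCC(=O)OC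
F6 | step 1 | methyl (9Z,12S)-12-acetoxyoctadec-9-enoate | CCCCCC[C@H](OC(C)=O)C/C=C\CCCCCCCC(=O)OC
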